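## Analysis of the target

The target 22 is a bicyclo[3.3.1]nonane-2,4,9-trione. Ring B (C1–C2–C3–C4–C5–C9) holds an enolised 1,3-diketone at C2/C4 with an isobutyryl group on C3. Ring A (C1–C8–C7–C6–C5–C9) shares with it the bridgehead methines C1 and C5 and the bridging ketone C9. There are four stereocentres: C1 and C5, whose relation is fixed by the bicycle; the quaternary C8 (methyl and 4-methylpent-3-enyl), bonded directly to C1; and C7 (prenyl). The C7 prenyl group lies on the ring B side (endo, axial on a chair ring A). It is cis to the C8 methyl group and trans to the homoprenyl chain, which is axial on the face of ring A from which C9 rises. The sensitive groups are the acyl-β-diketone (a strong vinylogous acid whose enol ethers are acylating agents), the unhindered C9 ketone between two acidic bridgehead hydrogens, and two trisubstituted alkenes that suffer from acid, electrophilic halogen and carbon radicals five atoms away. The synthesis is hard because C1–C8 joins a bridgehead to a quaternary carbon, because the 7-endo arrangement is the more congested one, and because unsubstituted bridgeheads let ring B precursors aromatise. The plan rests on two features: ring B with its C3 acyl group has the carbon and oxygen pattern of an acylphloroglucinol, with C1 and C5 meta to each other; and the C6–C7–C8 bridge, with cis one-carbon branches on C7 and C8, maps onto a 3-(halomethyl)butenolide whose lactone ring ties the two branches together.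

## Retrosynthetic reasoning

**22 ⇐ 21 ⇐ 20.** The last two operations only unmask. Cutting the O–methyl bond of 21 returns the enol, and 21 comes from carbinol 20 by oxidation at C9. Both masks are needed: the nucleophiles that must act on the lactone carbonyl would first attack a free C9 ketone, and a free enol would be turned into a vinylogous acyl halide by the halogenating reagent. C9 is therefore carried as its alcohol from the hydride step to the penultimate step, and the enol as its methyl ether only through the electrophilic and radical steps.

**20 ⇐ 19 ⇐ 18 ⇐ 17.** The C8 methyl group is traced to a CH2OH group by cutting C–O at the neopentyl carbon. Iodide 19 is reduced by a radical chain, and 19 comes from alcohol 18, the methyl ether of 17. The forward steps must keep the primary radical from closing onto either alkene and must leave the C9 carbinol alone.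

**17 ⇐ 16 ⇐ 14.** The prenyl group is cut twice: at its C=C bond (olefination of δ-lactol 16 by an isopropylidene ylide), and between its first and second carbon (one-carbon homologation of γ-lactol 14 by a methoxymethylene ylide, then hydrolysis). In 14 the C7 branch is at the aldehyde level and the C8 branch at the alcohol level, so the two branches never have to be told apart as a diol. This matters because a 1,4-diol would close to a tetrahydrofuran on activation, and an organocopper coupling on a C7 iodide would meet the electrophilic enol ether.

**14 ⇐ 13 ⇐ 12.** Lactol 14 arises from lactone 13 by partial reduction, which also takes C9 to the carbinol. Lactone 13 comes from 12 by exchange of both bridgehead chlorines for hydrogen through bridgehead radicals, which cannot invert.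

**12 ⇒ 4 + 10.** The central disconnection cuts C5–C6 and C1–C8, the only two bonds that join the C6–C7–C8 bridge to ring B.
- What is gained: ring B returns as an aromatic ring with every oxygen and the acyl group in place, and the bridge returns as butenolide 10, which already carries both C8 substituents and the C7 branch in the right cis relation. One ring, two skeletal bonds and all four stereocentres come from two achiral partners in one operation.
- What the forward reaction must do: alkylate a chlorine-bearing ring carbon of 4 rather than oxygen or the acyl-bearing carbon, then add the second chlorine-bearing carbon to the fully substituted β-carbon of the butenolide through a chair, under a chiral counter-ion that fixes the absolute sense.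
- Why chlorine: it keeps C1 and C5 tetrahedral after each C–C bond formation, so the ring cannot re-aromatise, and it can later be replaced by hydrogen.

**4 ⇐ 3 ⇐ 1 + 2.** The two C–Cl bonds and the ring–acyl bond are cut; both forward reactions are electrophilic aromatic substitutions on a symmetrical triphenol.

**10 ⇐ 9 ⇐ 5 + 6.** Bromide 10 comes from alcohol 9. Butenolide 9 is cut at the bond from the α-carbon to the lactone carbonyl and at the bond from the β-carbon to the homoprenyl chain, which is an alkyne carbometalation followed by carboxylation. Diol 6 supplies the four-carbon chain with both CH2O groups, and Grignard reagent 7 (from 5) supplies the side chain. Alkoxide-directed anti addition places the new carboxyl group cis to a CH2O group, as lactonisation requires, and the symmetry of 6 removes any regiochemical question.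

## Alternatives that were turned down

**Alternative 1:** Ring A is cut at C7–C8 and C1–C9, as a diene and a dienophile held together by an ester tether.
- Forward key step: a 1-silyloxy diene carrying an ester on C5 adds intramolecularly to a β,β-disubstituted enoate and gives cyclohexene A1. In A1 a cis-fused δ-lactone joins the C8 CH2O branch to a C7 acetic acid residue, and C9 bears a silyl ether.
- For it: a suprafacial cycloaddition through a short tether fixes the C7/C8 relation reliably. The δ-lactone already contains the first two carbons of the prenyl group, so one olefination would finish that chain. On this point A1 is better than 12, which needs a homologation.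
- Against it: the dienophile forms a quaternary carbon, the ester tether prefers the conformation that keeps diene and dienophile apart, and the ester on the diene makes the pair electronically mismatched. After A1, ring B is still missing: C5 must be set by reduction of the unsaturated ester, C9 oxidised, and a C2–C3–C4 unit with the acyl group bridged between two epimerisable ester carbons on the face of the C7 substituent. An extra element is needed for the absolute configuration.
- Comparison: as a single reaction the cycloaddition is surer than step 5. The chosen strategy offers in its place both rings, all four stereocentres, the full oxidation pattern of ring B and the acyl group in one step, and far fewer operations after it.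

**Alternative 2:** Ring B is cut at C1–C2.
- Forward key step: a fully substituted ring A cyclohexanone carries the C5 side arm (C4 as a methoxy-bearing carbon, C3, and C2 as an aryl ester) and its C9 oxygen as the silyl enol ether towards C1. A nucleophilic trigger frees the C1 enolate regiospecifically, and it acylates intramolecularly to give A2.
- For it: every reaction type is established on this ring system. The substituents at C7, C8 and C5 are introduced one after another on a cyclohexenone, each trans to its neighbour, which is the arrangement the 7-endo series needs. Both side chains are final from the start, so no deoxygenation or chain extension is required. On confidence in the individual steps and in the relative configuration this alternative is stronger than the chosen plan.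
- Against it: the sequence is linear, and each ring A stereocentre costs one or two steps. The absolute configuration must be brought in with the first conjugate addition. The acylation at C1 takes place next to quaternary C8 and is reversible. After A2 the C4 oxidation level must still be raised and C3 acylated.
- Comparison: the chosen route offers convergence (two fragments of two steps each), catalytic control of the absolute configuration, and the acyl group and full oxidation level of ring B from the beginning.

**Alternative 3:** Ring A is cut at C1–C8.
- Forward key step: an acyclic β-keto ester carbanion at C1 adds 6-exo-trig to a (Z)-β-methyl enoate. Allylic strain around the C7 stereocentre fixes the face and gives cyclohexanone A3, whose quaternary C8 carries methyl and an acetate arm.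
- For it: the difficult C1–C8 bond is made early, in an unstrained monocycle, by a well-precedented closure. The prenyl and methyl groups are in place, and only C7 has to be made enantioselectively. On the security of the quaternary-centre-forming event it is stronger than step 5, where that bond joins two fully substituted carbons.
- Against it: A3 holds only ring A. The acetate arm must be extended to the homoprenyl chain, C5 must be functionalised, and a C2–C3–C4 unit must be bridged across C1 and C5 on the face of the C7 prenyl group. That is the congested face, which diaxial bridging of a cyclohexanone is expected to avoid, so the endo relation is left to the least controllable step.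
- Comparison: in the chosen strategy the relation between the bridge and C7/C8 is decided while ring A closes onto an existing ring B, and the annulation partner fixes C7/C8 by its ring.

Key step: step 5

## Remarks on the chemistry (assumptions)

- Skeleton numbering C1–C9 of the target is used for all bicyclic compounds.
- Catalyst sense: the cinchonidinium salt is written. Whether it or its cinchoninium pseudo-enantiomer gives the C5 configuration drawn has to be established, and the other salt is used if needed.
- C9 carbinol: 14–20 are drawn with the C9 hydroxyl on the ring A side (hydride from the ring B face). The epimer would serve equally, because C9 is a ketone again after step 13.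
- Enol ether: 18–21 are drawn as the C4 O-methyl regioisomer (the oxygen remote from C8). The C2 isomer would behave alike and gives the same 22.
- Lactols 14 and 16 are anomeric mixtures; the anomeric carbon is left undefined in their SMILES.

## Route

Step 1
Reactants: 1 phloroglucinol; 2 isobutyryl chloride
Product: 3 1-(2,4,6-trihydroxyphenyl)-2-methylpropan-1-one
Conditions: AlCl3 (3.5 equiv), PhNO2–CH2Cl2, 0 °C → 60 °C; aq. HCl
Reagents that add atoms: none
Why: Friedel–Crafts acylation of the symmetrical triphenol; every ring carbon is equivalent and the chelated aryl ketone that forms is deactivated towards a second acylation.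

Step 2
Reactants: 3 1-(2,4,6-trihydroxyphenyl)-2-methylpropan-1-one
Product: 4 1-(3,5-dichloro-2,4,6-trihydroxyphenyl)-2-methylpropan-1-one
Conditions: SO2Cl2 (2.05 equiv), Et2O–CH2Cl2, 0 °C → rt
Reagents that add atoms: sulfuryl chloride ClS(Cl)(=O)=O
Why: Electrophilic aromatic chlorination at the only two ring carbons that bear hydrogen; two equivalents at low temperature should stop at the dichloride, because a third chlorination has to break aromaticity and is slower.

Step 3
Reactants: 5 5-bromo-2-methylpent-2-ene; 6 but-2-yne-1,4-diol
Product: 9 3-(hydroxymethyl)-4-(4-methylpent-3-enyl)furan-2(5H)-one, via Grignard reagent 7 (not isolated), via alkenylmagnesium adduct 8 (not isolated)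
Conditions: 5, Mg, THF, 40 °C; then 6 (7 in 3.5-fold excess), CuI (10 mol %), THF, 0 °C → reflux; CO2 (g), 0 °C → rt; 2 M HCl, rt
Reagents that add atoms: carbon dioxide O=C=O; magnesium [Mg] (kept only in 7 and 8)
Why: Copper-catalysed anti-carbomagnesiation of a propargylic alkoxide: the alkoxide directs 7 across the triple bond so that the new C–Mg bond is held cis to one CH2O group in a five-membered chelate, and carboxylation of that alkenyl Grignard followed by acid gives the cis hydroxy acid, which lactonises. The symmetry of 6 makes regiochemistry moot; the homoprenyl group ends on the β-carbon and the second CH2OH on the α-carbon of the butenolide.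

Step 4
Reactants: 9 3-(hydroxymethyl)-4-(4-methylpent-3-enyl)furan-2(5H)-one
Product: 10 3-(bromomethyl)-4-(4-methylpent-3-enyl)furan-2(5H)-one
Conditions: CBr4, PPh3, CH2Cl2, 0 °C
Reagents that add atoms: tetrabromomethane BrC(Br)(Br)Br
Why: Appel reaction; the primary allylic alcohol is displaced by bromide at the oxyphosphonium stage under neutral conditions that leave the lactone and the trisubstituted alkene alone.

Step 5
Reactants: 4 1-(3,5-dichloro-2,4,6-trihydroxyphenyl)-2-methylpropan-1-one; 10 3-(bromomethyl)-4-(4-methylpent-3-enyl)furan-2(5H)-one
Product: 12 1,5-dichloro lactone-fused bicyclic acyl-trione, via chlorodienone 11 (not isolated)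
Conditions: CsOH·H2O (4 equiv), N-(9-anthracenylmethyl)-O-allylcinchonidinium bromide (15 mol %), 4 Å MS, CH2Cl2–PhMe, −50 °C → −20 °C, slow addition of 10 (1.05 equiv); aq. HCl
Reagents that add atoms: none
Why: Proposed new method: the ammonium/caesium phenoxide of 4 is alkylated by 10 at a chlorine-bearing ring carbon (SN2 at CH2Br; an SN2′ entry at the β-carbon followed by Michael addition to the resulting methylene lactone would lead to the same skeleton), which gives the non-aromatic chlorodienone 11 because that carbon cannot tautomerise back, and the enolate carbon that still bears chlorine (C1) then adds to the butenolide β-carbon before the lactone enolate is protonated. The closest known reaction types are the alkylative dearomatisation–annulation of 3,5-dialkyl acylphloroglucinols with 2-(acyloxymethyl) enals and the phase-transfer C-alkylation and Michael addition of 2-chloro-1,3-dicarbonyl compounds; new here are chlorine as the blocking substituent and a β,β-disubstituted butenolide as acceptor. Ring A (C1–C8–C7–C6–C5–C9) closes 6-endo-trig through a chair; the γ-lactone is carried in and no other ring is formed. C5 is set in the intermolecular alkylation by the chiral ion pair, which tells the two enantiotopic faces of a C–Cl carbon apart, and C1 has no freedom because the bridge can only close on the face of ring B that carries C6. At C8 the planar lactone enolate holds the CH2O branch in the plane of trigonal C7, hence equatorial on the chair, so the homoprenyl chain (cis to C6 on the butenolide) becomes axial on the C9 side; the boat alternative would push the enolate oxygen against the C9 oxygen. C7 is set by protonation of the lactone enolate from the open exo face, which puts the carbonyl endo and gives the cis-fused γ-lactone, the less strained fusion at a quaternary junction. The step needs C- over O-alkylation and reaction at C–Cl rather than at the acyl-bearing C3: the soft allylic bromide and a tight ion pair in a non-polar medium favour carbon, C3 is the most hindered and least charged carbon, and one equivalent of 10 at low temperature guards against a second alkylation and against hydroxide attack at the activated C9 carbonyl.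

Step 6
Reactants: 12 1,5-dichloro lactone-fused bicyclic acyl-trione
Product: 13 bridgehead-H lactone acyl-trione
Conditions: Bu3SnH (4 equiv), (PhSe)2 (10 mol %), AIBN, PhH, 80 °C; aq. KF
Reagents that add atoms: none
Why: Radical chain dehalogenation of α-chloro ketones; both bridgehead radicals are pyramidal and take up hydrogen with retention, so C1 and C5 keep their configuration. Benzeneselenol formed in the flask from (PhSe)2 transfers hydrogen fast enough to outrun 5-exo addition of the C1 radical to the homoprenyl alkene.

Step 7
Reactants: 13 bridgehead-H lactone acyl-trione
Product: 14 C9-hydroxy γ-lactol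
Conditions: i-Bu2AlH (4.5 equiv), CH2Cl2–PhMe, −78 °C; MeOH, aq. potassium sodium tartrate
Reagents that add atoms: none
Why: Low-temperature hydride reduction: the acidic enol first becomes an aluminium enolate that resists hydride, the γ-lactone stops at the lactol (stable tetrahedral aluminate at −78 °C), and the C9 ketone is taken to the carbinol on purpose so that it is masked during the two olefinations. Hydride is expected from the flat ring B face, and C7 is untouched because the lactol stays closed.

Step 8
Reactants: 14 C9-hydroxy γ-lactol
Product: 16 C9-hydroxy δ-lactol, via methyl enol ether 15 (not isolated)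
Conditions: Ph3P(CH2OMe)Cl (6 equiv), KN(SiMe3)2 (5.8 equiv), THF, 0 °C → rt; then 1 M HCl, THF, rt
Reagents that add atoms: (methoxymethyl)triphenylphosphonium chloride COC[P+](c1ccccc1)(c1ccccc1)c1ccccc1.[Cl-]; water O
Why: Wittig olefination of the lactol through its hydroxy aldehyde form; excess ylide first deprotonates the enol and the hydroxyl groups, and the enolate shields ring B. Acid hydrolysis of the enol ether gives the homologous aldehyde, which the C8 CH2OH traps as the six-membered lactol; the two branches stay at different oxidation levels.

Step 9
Reactants: 16 C9-hydroxy δ-lactol
Product: 17 C7-prenyl C8-hydroxymethyl C9-carbinol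
Conditions: Ph3P(i-Pr)I (6 equiv), n-BuLi (5.8 equiv), THF, 0 °C → rt; aq. NH4Cl
Reagents that add atoms: isopropyltriphenylphosphonium iodide CC(C)[P+](c1ccccc1)(c1ccccc1)c1ccccc1.[I-]
Why: Wittig olefination of the δ-lactol with the isopropylidene ylide completes the prenyl group; no E/Z question arises because the new alkene carbon carries two methyl groups, and C7 is no longer α to a carbonyl group.

Step 10
Reactants: 17 C7-prenyl C8-hydroxymethyl C9-carbinol
Product: 18 O-methyl enol ether of 17
Conditions: Me3SiCHN2 (1.5 equiv), MeOH–PhMe, 0 °C
Reagents that add atoms: (trimethylsilyl)diazomethane C[Si](C)(C)C=[N+]=[N-]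
Why: O-Methylation of a vinylogous acid by a diazoalkane; only the acidic enol protonates the reagent, so both alcohols stay free. The ether masks the enol against the phosphonium iodide and the periodinane of the next steps.

Step 11
Reactants: 18 O-methyl enol ether of 17
Product: 19 C8-iodomethyl compound
Conditions: PPh3, I2, imidazole (premixed), PhMe, 70 °C
Reagents that add atoms: iodine II
Why: Garegg–Samuelsson (Appel-type) iodination, selective for the primary alcohol; the C9 carbinol between two bridgeheads is hindered and cannot be displaced. The neopentyl-type position needs heating, and premixing the reagents leaves no free iodine for the alkenes.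

Step 12
Reactants: 19 C8-iodomethyl compound
Product: 20 C8-methyl C9-carbinol methyl ether
Conditions: Bu3SnH (1.5 equiv), (PhSe)2 (10 mol %), Et3B, air, PhMe, 0 °C → rt
Reagents that add atoms: none
Why: Radical chain deiodination; selenol-mediated hydrogen transfer at low temperature is intended to be faster than 5-exo cyclisation of the primary radical onto either trisubstituted alkene. No stereocentre is touched, and C8 now carries methyl and homoprenyl.

Step 13
Reactants: 20 C8-methyl C9-carbinol methyl ether
Product: 21 O-methyl ether of the target
Conditions: Dess–Martin periodinane, NaHCO3, CH2Cl2, rt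
Reagents that add atoms: none
Why: Dess–Martin oxidation of the secondary alcohol restores the C9 ketone under non-acidic, non-nucleophilic conditions that spare the alkenes and the vinylogous ester; the C9 stereocentre made in step 7 is erased.

Step 14
Reactants: 21 O-methyl ether of the target
Product: 22 target (CNP0285183.2)
Conditions: LiCl (10 equiv), DMSO, 120 °C; aq. HCl
Reagents that add atoms: none
Why: Nucleophilic O-demethylation of a vinylogous ester: chloride attacks the methyl group in a dipolar aprotic solvent, the acyl-dione anion being a very good leaving group, and acidification gives the enol. Either enol-ether regioisomer converges on 22.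

## Compound list

1 | phloroglucinol (benzene-1,3,5-triol) | Oc1cc(O)cc(O)c1 | starting material
2 | isobutyryl chloride | CC(C)C(Cl)=O | starting material
3 | 1-(2,4,6-trihydroxyphenyl)-2-methylpropan-1-one | CC(C)C(=O)c1c(O)cc(O)cc1O | intermediate
4 | 1-(3,5-dichloro-2,4,6-trihydroxyphenyl)-2-methylpropan-1-one | CC(C)C(=O)c1c(O)c(Cl)c(O)c(Cl)c1O | intermediate
5 | 5-bromo-2-methylpent-2-ene | CC(C)=CCCBr | starting material
6 | but-2-yne-1,4-diol | OCC#CCO | starting material
7 | (4-methylpent-3-enyl)magnesium bromide | CC(C)=CCC[Mg]Br | intermediate
8 | (Z)-3-(bromomagnesio)-2-(4-methylpent-3-enyl)but-2-ene-1,4-diol bis(bromomagnesium) alkoxide (Mg cis to the C1 CH2O group) | CC(C)=CCC/C(CO[Mg]Br)=C(\CO[Mg]Br)[Mg]Br | intermediate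
9 | 3-(hydroxymethyl)-4-(4-methylpent-3-enyl)furan-2(5H)-one | CC(C)=CCCC1=C(CO)C(=O)OC1 | intermediate
10 | 3-(bromomethyl)-4-(4-methylpent-3-enyl)furan-2(5H)-one | CC(C)=CCCC1=C(CBr)C(=O)OC1 | intermediate
11 | chlorodienone: 4 alkylated at one C–Cl carbon (C5) by the butenolide CH2 group, other C–Cl carbon still enolised | CC(C)=CCCC1=C(C[C@]2(Cl)C(=O)C(C(=O)C(C)C)=C(O)C(Cl)=C2O)C(=O)OC1 | intermediate
12 | 1,5-dichloro-2-hydroxy-3-isobutyrylbicyclo[3.3.1]non-2-ene-4,9-dione with a cis-fused γ-lactone from the C8 CH2O branch (equatorial) to the C7 carbonyl (endo); homoprenyl axial on C8 | CC(C)=CCC[C@]13COC(=O)[C@@H]3C[C@]2(Cl)C(=O)C(C(=O)C(C)C)=C(O)[C@@]1(Cl)C2=O | intermediate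
13 | 12 with hydrogen in place of both bridgehead chlorines | CC(C)=CCC[C@]13COC(=O)[C@@H]3C[C@@H]2C(=O)C(C(=O)C(C)C)=C(O)[C@H]1C2=O | intermediate
14 | 13 with the lactone carbonyl reduced to the γ-lactol (anomeric mixture) and C9 reduced to the carbinol (OH on the ring A side) | CC(C)=CCC[C@]13COC(O)[C@@H]3C[C@@H]2C(=O)C(C(=O)C(C)C)=C(O)[C@H]1[C@@H]2O | intermediate
15 | ring-opened enol ether: C7 2-methoxyvinyl (E/Z mixture), C8 CH2OH, C9 carbinol | CC(C)=CCC[C@@]1(CO)[C@H](C=COC)C[C@@H]2C(=O)C(C(=O)C(C)C)=C(O)[C@H]1[C@@H]2O | intermediate
16 | δ-lactol (anomeric mixture) between the C7 CH2CHO arm and the C8 CH2OH, C9 carbinol | CC(C)=CCC[C@]13COC(O)C[C@@H]3C[C@@H]2C(=O)C(C(=O)C(C)C)=C(O)[C@H]1[C@@H]2O | intermediate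
17 | C7 prenyl (endo), C8 CH2OH and homoprenyl, C9 carbinol, free enol | CC(C)=CCC[C@@]1(CO)[C@H](CC=C(C)C)C[C@@H]2C(=O)C(C(=O)C(C)C)=C(O)[C@H]1[C@@H]2O | intermediate
18 | C4 O-methyl enol ether of 17 | CC(C)=CCC[C@@]1(CO)[C@H](CC=C(C)C)C[C@@H]2C(OC)=C(C(=O)C(C)C)C(=O)[C@H]1[C@@H]2O | intermediate
19 | 18 with C8 CH2I in place of CH2OH | CC(C)=CCC[C@@]1(CI)[C@H](CC=C(C)C)C[C@@H]2C(OC)=C(C(=O)C(C)C)C(=O)[C@H]1[C@@H]2O | intermediate
20 | C8 methyl compound, C9 carbinol, C4 O-methyl enol ether | CC(C)=CCC[C@@]1(C)[C@H](CC=C(C)C)C[C@@H]2C(OC)=C(C(=O)C(C)C)C(=O)[C@H]1[C@@H]2O | intermediate
21 | C4 O-methyl enol ether of the target (C9 ketone) | CC(C)=CCC[C@@]1(C)[C@H](CC=C(C)C)C[C@@H]2C(OC)=C(C(=O)C(C)C)C(=O)[C@H]1C2=O | intermediate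
22 | CNP0285183.2 | CC(C)=CCC[C@@]1(C)[C@H](CC=C(C)C)C[C@@H]2C(=O)C(C(=O)C(C)C)=C(O)[C@H]1C2=O | target

## Step count and least certain steps

Total: 14 steps. Longest linear sequence: 12 steps (steps 3–14 from 5 and 6; equally steps 1, 2 and 5–14 from 1).

**Step 5 (key step).** Several processes can divert it:
- alkylation on oxygen or at the acyl-bearing carbon instead of a C–Cl carbon;
- chlorine transfer from the chlorodienone to a second phenoxide, or hydroxide attack at the doubly activated C9 carbonyl with ring cleavage;
- reversible oxa-Michael closure through the C9 enolate oxygen;
- slow or reversible C1–C8 bond formation, because two fully substituted carbons are joined, or a boat-type closure that inverts C8;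
- weak discrimination of the two enantiotopic faces of a C–Cl carbon by the ion pair.

Fallback with known reaction types, from 3 and 10 back to 12: DBU-mediated C-alkylation of 3 with 10 in THF gives the aromatic C-alkyl acylphloroglucinol F1. N-Chlorosuccinimide (2 equiv) first chlorinates the free ring position and then the alkyl-bearing carbon (ipso-chlorination of an alkylphenol to a 4-alkyl-4-chlorocyclohexadienone), giving the racemic chlorodienone F2. K2CO3 in MeCN effects the intramolecular Michael addition of the 2-chloro-1,3-dicarbonyl anion to the racemic annulation product F3, which is resolved as its salt with (R)-1-phenylethylamine (the acyl-dione is a strong acid) to return 12. This gives up catalytic enantiocontrol but separates the dearomatisation from the C–C bond formation; it does not remove the difficulty of the C1–C8 closure itself.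

**Step 6.** The C1 bridgehead radical may cyclise 5-exo onto the homoprenyl alkene before hydrogen transfer, and chlorine abstraction may be slow at a bridgehead where the radical gains no conjugation. Fallback from 12 to 13: two-electron reduction with zinc dust in AcOH–THF at rt, which passes through zinc enolates (allowed at the bridgeheads of a bicyclo[3.3.1]nonane) and leaves no free radical next to the alkene; no new compound.

**Step 8.** C7 may epimerise by enolisation of the ring-opened hydroxy aldehyde under the basic ylide (the exo aldehyde is less congested), and the hindered lactol may open too reluctantly for full conversion. Fallback from 14 to 16: non-basic titanium-mediated methylenation (Zn, CH2Br2, TiCl4) gives the C7 vinyl compound F4. Hydroboration of the monosubstituted alkene with 9-BBN and oxidation with NaBO3 gives the triol F5. PhI(OAc)2/TEMPO oxidises the unhindered primary alcohol, and the lactol that follows, to the δ-lactone F6. i-Bu2AlH at −78 °C then gives 16.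

**Step 11 (with step 12).** Displacement at the neopentyl-type carbon is slow, and in that time the C9 carbinol may be activated, iodide may remove the O-methyl group, or an alkene may participate. In step 12 the primary radical may still close 5-exo. Fallback from 17 to 20, polar throughout: TsCl, Et3N and DMAP sulfonylate the primary alcohol to the tosylate F7 (an enol tosylate formed on the way passes its sulfonyl group on or is cleaved with K2CO3/MeOH). LiBHEt3 in THF at 65 °C, which leaves the enolate and the alkenes alone, displaces the tosylate by hydride and gives the C8 methyl compound F8. Me3SiCHN2 then gives 20.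

**Step 3.** The Grignard reagent may only deprotonate the diol without adding (the dialkoxide is a poor acceptor for a primary alkyl Grignard reagent), partial syn addition would give an acid that cannot lactonise, and carboxylation may be incomplete. Fallback from 5 to 9: zinc insertion (Zn, LiCl, THF) converts 5 into the organozinc reagent F9. Negishi coupling with commercial 3,4-dibromofuran-2(5H)-one F10 [Pd(PPh3)4, THF], which reacts at C4 (the vinylogous acyl bromide position), gives the bromobutenolide F11. Stille coupling with (tributylstannyl)methanol [Pd(PPh3)4, dioxane, 100 °C] gives 9.

## Further compounds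

F1 | step 5 | 3-{[2,4,6-trihydroxy-3-(2-methylpropanoyl)phenyl]methyl}-4-(4-methylpent-3-enyl)furan-2(5H)-one | CC(C)=CCCC1=C(Cc2c(O)cc(O)c(C(=O)C(C)C)c2O)C(=O)OC1
F2 | step 5 | racemic chlorodienone (constitution of 11) | CC(C)=CCCC1=C(CC2(Cl)C(=O)C(C(=O)C(C)C)=C(O)C(Cl)=C2O)C(=O)OC1
F3 | step 5 | racemic 12 (both enantiomers, relative configuration of 12) | CC(C)=CCC[C@]13COC(=O)[C@@H]3C[C@]2(Cl)C(=O)C(C(=O)C(C)C)=C(O)[C@@]1(Cl)C2=O.CC(C)=CCC[C@@]13COC(=O)[C@H]3C[C@@]2(Cl)C(=O)C(C(=O)C(C)C)=C(O)[C@]1(Cl)C2=O
F0 | step 6 | none | none
F4 | step 8 | C7 vinyl, C8 CH2OH, C9 carbinol, free enol | CC(C)=CCC[C@@]1(CO)[C@H](C=C)C[C@@H]2C(=O)C(C(=O)C(C)C)=C(O)[C@H]1[C@@H]2O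
F5 | step 8 | C7 2-hydroxyethyl, C8 CH2OH, C9 carbinol, free enol | CC(C)=CCC[C@@]1(CO)[C@H](CCO)C[C@@H]2C(=O)C(C(=O)C(C)C)=C(O)[C@H]1[C@@H]2O
F6 | step 8 | δ-lactone corresponding to lactol 16 | CC(C)=CCC[C@]13COC(=O)C[C@@H]3C[C@@H]2C(=O)C(C(=O)C(C)C)=C(O)[C@H]1[C@@H]2O
F7 | step 11 | primary tosylate of 17 | CC(C)=CCC[C@@]1(COS(=O)(=O)c3ccc(C)cc3)[C@H](CC=C(C)C)C[C@@H]2C(=O)C(C(=O)C(C)C)=C(O)[C@H]1[C@@H]2O
F8 | step 11 | C8 methyl compound, C9 carbinol, free enol | CC(C)=CCC[C@@]1(C)[C@H](CC=C(C)C)C[C@@H]2C(=O)C(C(=O)C(C)C)=C(O)[C@H]1[C@@H]2O
F9 | step 3 | (4-methylpent-3-enyl)zinc bromide | CC(C)=CCC[Zn]Br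
F10 | step 3 | 3,4-dibromofuran-2(5H)-one | O=C1OCC(Br)=C1Br
F11 | step 3 | 3-bromo-4-(4-methylpent-3-enyl)furan-2(5H)-one | CC(C)=CCCC1=C(Br)C(=O)OC1
A1 | alternative 1 | lactone-fused cyclohexene diester | CC(C)=CCC[C@]12COC(=O)C[C@@H]2C=C(C(=O)OC)[C@H](O[Si](C)(C)C(C)(C)C)[C@@H]1C(=O)OC
A2 | alternative 2 | 4-methoxybicyclo[3.3.1]nonane-2,9-dione (C4 epimer inconsequential) | CC(C)=CCC[C@@]1(C)[C@H](CC=C(C)C)C[C@@H]2[C@@H](OC)CC(=O)[C@H]1C2=O
A3 | alternative 3 | ring-A β-keto ester with C8 acetate arm | COC(=O)C[C@@]1(C)[C@H](CC=C(C)C)CCC(=O)[C@@H]1C(=O)OC
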